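**Plan**
- Cuts, in retrosynthetic order: C13=C14 (olefination with a cinnamyl phosphonate), C7–C8 (Wittig, then saturation), the two C–O bonds of the peroxide (C6–O and O–C3), C2=C3 together with the lactone C1–O bond, and C4–C5.
- Enabling feature: in the 1,2-dioxane the O–O bridge joins tertiary C6 to C3, and C3 lies β to the lactone carbonyl C1 of the fused γ-lactone. H2O2 can therefore supply both oxygens, one by opening a C6–C7 oxirane at C6 and one by conjugate addition to a C2=C3 butenolide.
- Forward order: C4–C5 by enolate alkylation, then the butenolide ring, then the 1,2-dioxane ring, then the C7–C16 chain by two olefinations placed around a diimide reduction.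
- Stereochemistry: C4 from (R)-lactic acid through its pivalaldehyde acetal, C6 from (S)-2-methylglycidol by inversion in the oxirane opening, C3 from the cis-selective ring closure directed by C4, and the E,E-diene from the phosphonate olefination and the E-cinnamyl reagent.

Key step: step 6

Remark: carbons are numbered along the chain (C1 lactone carbonyl, C3 peroxy methine, C4 and C6 the two methyl-bearing carbons, C7–C16 the side chain ending at the phenyl-bearing carbon). The alkene geometry formed in step 10 is taken as irrelevant because that bond is saturated in step 11.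

**Route**

Step 1
Reactants: 1 (R)-lactic acid
Product: 2 (2R,5R)-2-tert-butyl-5-methyl-1,3-dioxolan-4-one (cis)
Conditions: t-BuCHO, TsOH·H2O (cat.), H2SO4 (cat.), pentane, reflux, Dean–Stark; recrystallisation from pentane, −78 °C
Reagents that add atoms: pivalaldehyde, CC(C)(C)C=O
Why: Acid-catalysed acetalisation with azeotropic removal of water equilibrates towards the cis-dioxolanone, so the new acetal centre records the lactate configuration (self-regeneration of stereocentres) and the minor trans isomer is removed by crystallisation.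

Step 2
Reactants: 3 (S)-2-methylglycidol
Product: 4 [(2R)-2-methyloxiran-2-yl]methyl trifluoromethanesulfonate
Conditions: Tf2O, 2,6-lutidine, CH2Cl2, −78 °C to −40 °C; cold aqueous work-up, used crude
Reagents that add atoms: triflic anhydride, O=S(=O)(OS(=O)(=O)C(F)(F)F)C(F)(F)F
Why: O-Sulfonylation of the primary alcohol with a hindered pyridine base leaves the oxirane untouched and gives a leaving group reactive enough for an enolate at −78 °C; no bond to the stereocentre changes, and the descriptor becomes R only through the priority rules.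

Step 3
Reactants: 2 (2R,5R)-2-tert-butyl-5-methyl-1,3-dioxolan-4-one; 4 [(2R)-2-methyloxiran-2-yl]methyl trifluoromethanesulfonate
Product: 6 (2R,5S)-2-tert-butyl-5-methyl-5-{[(2S)-2-methyloxiran-2-yl]methyl}-1,3-dioxolan-4-one, via lithium enolate 5 (not isolated)
Conditions: LiN(i-Pr)2, THF, −78 °C; then 4, DMPU, −78 °C to −40 °C
Reagents that add atoms: none
Why: Enolate alkylation by direct SN2 displacement of the primary triflate occurs on the face anti to the tert-butyl group, so the new C4–C5 bond takes the place of the former C–H bond and the quaternary centre C4 is set with overall retention, while the oxirane stereocentre is not involved.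

Step 4
Reactants: 6 (2R,5S)-2-tert-butyl-5-methyl-5-{[(2S)-2-methyloxiran-2-yl]methyl}-1,3-dioxolan-4-one
Product: 7 (2R,5S)-2-tert-butyl-5-methyl-5-{[(2S)-2-methyloxiran-2-yl]methyl}-1,3-dioxolan-4-ol (both C4 epimers of the lactol)
Conditions: i-Bu2AlH, CH2Cl2, −78 °C; aq. KNaC4H4O6 work-up
Reagents that add atoms: none
Why: Partial reduction of a lactone with i-Bu2AlH at low temperature stops at the aluminium hemiacetal, and a 2,2-disubstituted oxirane is inert to the reagent at −78 °C.

Step 5
Reactants: 7 lactol (2R,5S)-2-tert-butyl-5-methyl-5-{[(2S)-2-methyloxiran-2-yl]methyl}-1,3-dioxolan-4-ol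
Product: 10 (5S)-5-methyl-5-{[(2S)-2-methyloxiran-2-yl]methyl}furan-2(5H)-one, via hydroxy aldehyde 8 (not isolated), via Z-hydroxy enoate 9 (not isolated)
Conditions: (CF3CH2O)2P(O)CH2CO2Me (excess), KN(SiMe3)2 (slightly less than the phosphonate), 18-crown-6, THF, −78 °C; then 7, −78 °C to −20 °C; aq. NH4Cl
Reagents that add atoms: methyl bis(2,2,2-trifluoroethyl)phosphonoacetate, COC(=O)CP(=O)(OCC(F)(F)F)OCC(F)(F)F
Why: Still–Gennari olefination of a lactol should proceed by base-induced opening of the hemiacetal with loss of pivalaldehyde and kinetically Z-selective olefination of the freed aldehyde, after which the cis-placed tertiary alkoxide closes the butenolide by 5-exo-trig acyl substitution with C4 as a spectator.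

Step 6
Reactants: 10 (5S)-5-methyl-5-{[(2S)-2-methyloxiran-2-yl]methyl}furan-2(5H)-one; 11 hydrogen peroxide
Product: 13 (3R,4aS,7aS)-3-(hydroxymethyl)-3,4a-dimethyltetrahydrofuro[3,2-c][1,2]dioxin-6(3H)-one (cis-fused peroxy-lactone with the C7 hydroxymethyl group on C6), via hydroxy hydroperoxide 12 (not isolated)
Conditions: H2O2 (dry Et2O solution, excess), H3PMo12O40 (cat.), Et2O, rt; water wash, solvent exchanged for CF3CH2OH without concentrating to dryness; then Et2NH, CF3CH2OH, rt
Reagents that add atoms: hydrogen peroxide (compound 11), OO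
Why: The heteropolyacid activates the oxirane oxygen and H2O2 attacks the tertiary carbon C6 from the rear in a borderline SN2 opening, which should give hydroxy hydroperoxide 12 with inversion at C6 and leave the former oxirane oxygen as the C7 hydroxyl; the closest known reaction is the H3PMo12O40-catalysed perhydrolysis of 2,2-disubstituted epoxides. Once the excess oxidant is washed out, Et2NH ionises the hydroperoxide and the peroxide anion adds to C3 of the butenolide, an amine-mediated intramolecular oxa-Michael addition of a hydroperoxide of the kind known for butenolides and enoates. The 1,2-dioxane closes in the 6-exo-trig mode through a chair-like transition state. C6 is controlled by the configuration of the glycidol-derived oxirane through stereospecific inversion, and C3 by C4, whose tether can deliver the peroxide only to the butenolide face it occupies, so the ring fusion should be cis. The step needs attack at the tertiary rather than the primary oxirane carbon, which the better stabilisation of positive charge at C6 under acid catalysis secures, and it needs OOH rather than the C7 OH as Michael donor, which the higher acidity and alpha-effect nucleophilicity of the hydroperoxide secure; the electron-poor butenolide alkene should be inert to the electrophilic peroxo-molybdenum species.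

Step 7
Reactants: 13 (3R,4aS,7aS)-3-(hydroxymethyl)-3,4a-dimethyltetrahydrofuro[3,2-c][1,2]dioxin-6(3H)-one
Product: 14 (3R,4aS,7aS)-3,4a-dimethyl-6-oxohexahydrofuro[3,2-c][1,2]dioxine-3-carbaldehyde (C7 aldehyde)
Conditions: Dess–Martin periodinane, CH2Cl2, 0 °C to rt
Reagents that add atoms: none
Why: Dess–Martin oxidation of the neopentyl-type primary alcohol is neutral and non-reducing, so the O–O bond and the lactone should survive, and the aldehyde has no alpha-hydrogen through which C6 could epimerise.

Step 8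
Reactants: 15 6-bromohexan-1-ol
Product: 16 [(6-bromohexyl)oxy](tert-butyl)dimethylsilane
Conditions: TBSCl, imidazole, DMF, rt
Reagents that add atoms: tert-butyldimethylsilyl chloride, CC(C)(C)[Si](C)(C)Cl
Why: Imidazole-promoted silylation of a primary alcohol is a standard protection and the primary bromide is untouched.

Step 9
Reactants: 16 [(6-bromohexyl)oxy](tert-butyl)dimethylsilane
Product: 17 (6-{[tert-butyl(dimethyl)silyl]oxy}hexyl)triphenylphosphonium bromide
Conditions: PPh3, MeCN, reflux
Reagents that add atoms: triphenylphosphine, c1ccc(cc1)P(c1ccccc1)c1ccccc1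
Why: SN2 quaternisation of triphenylphosphine by the unhindered primary bromide gives the Wittig salt.

Step 10
Reactants: 17 (6-{[tert-butyl(dimethyl)silyl]oxy}hexyl)triphenylphosphonium bromide; 14 C7 aldehyde
Product: 19 (3R,4aS,7aS)-3-[(1Z)-7-{[tert-butyl(dimethyl)silyl]oxy}hept-1-en-1-yl]-3,4a-dimethyltetrahydrofuro[3,2-c][1,2]dioxin-6(3H)-one, via phosphorus ylide 18 (not isolated)
Conditions: NaN(SiMe3)2 (slight deficit to 17), THF, 0 °C; then 14, −78 °C to 0 °C
Reagents that add atoms: none
Why: Wittig olefination with a non-stabilised ylide, pre-formed with a deficit of base so that no free amide meets the base-sensitive peroxy-lactone, should add to the non-enolisable aldehyde at −78 °C and give mainly the Z-alkene at C7=C8.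

Step 11
Reactants: 19 Z-alkene silyl ether
Product: 20 (3S,4aS,7aS)-3-(7-{[tert-butyl(dimethyl)silyl]oxy}heptyl)-3,4a-dimethyltetrahydrofuro[3,2-c][1,2]dioxin-6(3H)-one
Conditions: KO2CN=NCO2K (excess, in portions), AcOH, MeOH/CH2Cl2, 0 °C to rt
Reagents that add atoms: none
Why: Diimide reduction transfers two hydrogens in a concerted syn fashion to the isolated disubstituted alkene and leaves the O–O bond intact, which catalytic hydrogenation would cleave; no stereocentre is touched, and the C6 descriptor changes only through the priority rules.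

Step 12
Reactants: 20 saturated silyl ether
Product: 21 (3S,4aS,7aS)-3-(7-hydroxyheptyl)-3,4a-dimethyltetrahydrofuro[3,2-c][1,2]dioxin-6(3H)-one
Conditions: HF·pyridine, THF/pyridine, 0 °C to rt
Reagents that add atoms: none
Why: Desilylation with buffered HF avoids basic fluoride sources that could start a retro-oxa-Michael or Kornblum–DeLaMare fragmentation of the peroxy-lactone.

Step 13
Reactants: 21 C13 alcohol
Product: 22 7-[(3S,4aS,7aS)-3,4a-dimethyl-6-oxohexahydrofuro[3,2-c][1,2]dioxin-3-yl]heptanal
Conditions: Dess–Martin periodinane, CH2Cl2, 0 °C to rt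
Reagents that add atoms: none
Why: Dess–Martin oxidation of the primary alcohol to the aldehyde is again neutral and compatible with the peroxide.

Step 14
Reactants: 22 C13 aldehyde; 23 diethyl cinnamylphosphonate
Product: 25 plakortolide R, (3S,4aS,7aS)-3,4a-dimethyl-3-[(7E,9E)-10-phenyldeca-7,9-dien-1-yl]tetrahydrofuro[3,2-c][1,2]dioxin-6(3H)-one, via lithiated phosphonate 24 (not isolated)
Conditions: n-BuLi (slight deficit to 23), THF/DMPU, −78 °C; then 22, −78 °C to rt
Reagents that add atoms: none
Why: Horner–Wadsworth–Emmons olefination with an allylic phosphonate should work because the pre-formed delocalised anion adds to the aldehyde at −78 °C faster than it deprotonates the lactone, and elimination from the equilibrated adduct gives the new C13=C14 bond with E geometry while the E-cinnamyl alkene is carried through unchanged.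

**Compound list**

1 | (R)-lactic acid, (2R)-2-hydroxypropanoic acid | C[C@@H](O)C(=O)O | starting material
2 | (2R,5R)-2-tert-butyl-5-methyl-1,3-dioxolan-4-one (cis) | C[C@H]1O[C@H](OC1=O)C(C)(C)C | intermediate
3 | (S)-2-methylglycidol, [(2S)-2-methyloxiran-2-yl]methanol | C[C@@]1(CO1)CO | starting material
4 | [(2R)-2-methyloxiran-2-yl]methyl trifluoromethanesulfonate | C[C@@]1(CO1)COS(=O)(=O)C(F)(F)F | intermediate
5 | lithium (2R)-2-tert-butyl-5-methyl-1,3-dioxol-4-olate (enolate of 2) | CC1=C([O-])O[C@@H](O1)C(C)(C)C.[Li+] | intermediate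
6 | (2R,5S)-2-tert-butyl-5-methyl-5-{[(2S)-2-methyloxiran-2-yl]methyl}-1,3-dioxolan-4-one | C[C@@]1(C[C@@]2(C)CO2)O[C@H](OC1=O)C(C)(C)C | intermediate
7 | (2R,5S)-2-tert-butyl-5-methyl-5-{[(2S)-2-methyloxiran-2-yl]methyl}-1,3-dioxolan-4-ol (both C4 epimers) | C[C@@]1(C[C@@]2(C)CO2)O[C@H](OC1O)C(C)(C)C | intermediate
8 | (2S)-2-hydroxy-2-methyl-3-[(2S)-2-methyloxiran-2-yl]propanal | C[C@@](O)(C=O)C[C@@]1(C)CO1 | intermediate
9 | methyl (2Z,4S)-4-hydroxy-4-methyl-5-[(2S)-2-methyloxiran-2-yl]pent-2-enoate | COC(=O)/C=C\[C@@](C)(O)C[C@@]1(C)CO1 | intermediate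
10 | (5S)-5-methyl-5-{[(2S)-2-methyloxiran-2-yl]methyl}furan-2(5H)-one | C[C@@]1(CO1)C[C@]2(C)OC(=O)C=C2 | intermediate
11 | hydrogen peroxide | OO | starting material
12 | (5S)-5-[(2R)-2-hydroperoxy-3-hydroxy-2-methylpropyl]-5-methylfuran-2(5H)-one | C[C@@](CO)(OO)C[C@]1(C)OC(=O)C=C1 | intermediate
13 | (3R,4aS,7aS)-3-(hydroxymethyl)-3,4a-dimethyltetrahydrofuro[3,2-c][1,2]dioxin-6(3H)-one | C[C@]1(CO)C[C@]2(C)OC(=O)C[C@@H]2OO1 | intermediate
14 | (3R,4aS,7aS)-3,4a-dimethyl-6-oxohexahydrofuro[3,2-c][1,2]dioxine-3-carbaldehyde | C[C@]1(C=O)C[C@]2(C)OC(=O)C[C@@H]2OO1 | intermediate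
15 | 6-bromohexan-1-ol | OCCCCCCBr | starting material
16 | [(6-bromohexyl)oxy](tert-butyl)dimethylsilane | CC(C)(C)[Si](C)(C)OCCCCCCBr | intermediate
17 | (6-{[tert-butyl(dimethyl)silyl]oxy}hexyl)triphenylphosphonium bromide | CC(C)(C)[Si](C)(C)OCCCCCC[P+](c1ccccc1)(c1ccccc1)c1ccccc1.[Br-] | intermediate
18 | (6-{[tert-butyl(dimethyl)silyl]oxy}hexylidene)triphenylphosphorane | CC(C)(C)[Si](C)(C)OCCCCCC=P(c1ccccc1)(c1ccccc1)c1ccccc1 | intermediate
19 | (3R,4aS,7aS)-3-[(1Z)-7-{[tert-butyl(dimethyl)silyl]oxy}hept-1-en-1-yl]-3,4a-dimethyltetrahydrofuro[3,2-c][1,2]dioxin-6(3H)-one | C[C@]1(/C=C\CCCCCO[Si](C)(C)C(C)(C)C)C[C@]2(C)OC(=O)C[C@@H]2OO1 | intermediate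
20 | (3S,4aS,7aS)-3-(7-{[tert-butyl(dimethyl)silyl]oxy}heptyl)-3,4a-dimethyltetrahydrofuro[3,2-c][1,2]dioxin-6(3H)-one | C[C@]1(CCCCCCCO[Si](C)(C)C(C)(C)C)C[C@]2(C)OC(=O)C[C@@H]2OO1 | intermediate
21 | (3S,4aS,7aS)-3-(7-hydroxyheptyl)-3,4a-dimethyltetrahydrofuro[3,2-c][1,2]dioxin-6(3H)-one | C[C@]1(CCCCCCCO)C[C@]2(C)OC(=O)C[C@@H]2OO1 | intermediate
22 | 7-[(3S,4aS,7aS)-3,4a-dimethyl-6-oxohexahydrofuro[3,2-c][1,2]dioxin-3-yl]heptanal | C[C@]1(CCCCCCC=O)C[C@]2(C)OC(=O)C[C@@H]2OO1 | intermediate
23 | diethyl [(2E)-3-phenylprop-2-en-1-yl]phosphonate (diethyl cinnamylphosphonate) | CCOP(=O)(OCC)C/C=C/c1ccccc1 | starting material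
24 | lithium salt of the allylic carbanion of diethyl cinnamylphosphonate | CCOP(=O)(OCC)[CH-]/C=C/c1ccccc1.[Li+] | intermediate
25 | plakortolide R, (3S,4aS,7aS)-3,4a-dimethyl-3-[(7E,9E)-10-phenyldeca-7,9-dien-1-yl]tetrahydrofuro[3,2-c][1,2]dioxin-6(3H)-one | C[C@]1(CCCCCC/C=C/C=C/c2ccccc2)C[C@]2(C)OC(=O)C[C@@H]2OO1 | target

**Step count and risks**

Total step count: 14. Longest linear sequence: 11 steps from (R)-lactic acid (steps 1, 3, 4, 5, 6, 7, 10, 11, 12, 13, 14).

Steps most likely to fail:

Step 6. The oxirane may ionise at C6 before the peroxide is delivered, which would erode the C6 configuration. Attack may also occur at the primary oxirane carbon, or the hydroperoxide may be lost during the solvent change. The fallback gives up chiral-pool control of C6 and uses radical peroxidation of an alkene instead; it sets out from 2 and comes back to the route at 12, then 13. Enolate 5, made from 2 as in step 3, is alkylated with the known allylic bromide {[2-(bromomethyl)prop-2-en-1-yl]oxy}(tert-butyl)dimethylsilane to give (2R,5S)-2-tert-butyl-5-[2-({[tert-butyl(dimethyl)silyl]oxy}methyl)prop-2-en-1-yl]-5-methyl-1,3-dioxolan-4-one F1. Reduction with i-Bu2AlH gives the corresponding lactol F2. Still–Gennari olefination as in step 5 passes through (2S)-4-({[tert-butyl(dimethyl)silyl]oxy}methyl)-2-hydroxy-2-methylpent-4-enal F3 and methyl (2Z,4S)-6-({[tert-butyl(dimethyl)silyl]oxy}methyl)-4-hydroxy-4-methylhepta-2,6-dienoate F4 to (5S)-5-[2-({[tert-butyl(dimethyl)silyl]oxy}methyl)prop-2-en-1-yl]-5-methylfuran-2(5H)-one F5. Mukaiyama–Isayama peroxidation (Co(acac)2 with divalent cobalt, O2, Et3SiH, ClCH2CH2Cl) should place a triethylsilylperoxy group on tertiary C6 and give (5S)-5-{3-{[tert-butyl(dimethyl)silyl]oxy}-2-methyl-2-[(triethylsilyl)peroxy]propyl}-5-methylfuran-2(5H)-one F6 as a mixture of C6 epimers. Aqueous HF in MeCN removes both silyl groups and gives 12 together with its C6 epimer (5S)-5-[(2S)-2-hydroperoxy-3-hydroxy-2-methylpropyl]-5-methylfuran-2(5H)-one F7. Et2NH in CF3CH2OH cyclises both, and 13 is separated by chromatography from (3S,4aS,7aS)-3-(hydroxymethyl)-3,4a-dimethyltetrahydrofuro[3,2-c][1,2]dioxin-6(3H)-one F8.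

Step 3. Displacement at the hindered primary triflate may be slow enough for the enolate to decay, or the enolate may open the oxirane and scramble C6. The fallback uses a reactive allylic halide and installs the oxirane afterwards; it sets out from 2 and comes back at 6. Enolate 5 is alkylated with 3-bromo-2-methylprop-1-ene to give (2R,5S)-2-tert-butyl-5-methyl-5-(2-methylprop-2-en-1-yl)-1,3-dioxolan-4-one F9. Prilezhaev epoxidation with mCPBA in CH2Cl2 should give 6 together with its C6 epimer (2R,5S)-2-tert-butyl-5-methyl-5-{[(2R)-2-methyloxiran-2-yl]methyl}-1,3-dioxolan-4-one F10, and 6 is obtained by chromatographic separation, so that C6 then rests on separation rather than on the chiral pool.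

Step 5. The lactol may open sluggishly, so that olefination needs temperatures at which Z-selectivity falls and the tertiary alkoxide begins to attack the oxirane. The fallback builds the butenolide by ring-closing metathesis; it sets out from 7 and comes back at 10. Wittig methylenation of 7 (Ph3PCH3Br, KOt-Bu, THF), through hydroxy aldehyde 8, gives (2S)-2-methyl-1-[(2S)-2-methyloxiran-2-yl]but-3-en-2-ol F11. Acylation with acryloyl chloride, i-Pr2NEt and catalytic DMAP gives (2S)-2-methyl-1-[(2S)-2-methyloxiran-2-yl]but-3-en-2-yl prop-2-enoate F12. Ring-closing metathesis with the second-generation Grubbs catalyst in CH2Cl2 at 40 °C closes the butenolide 10 with loss of ethylene.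

**Further compounds**

F1 | step 6 | (2R,5S)-2-tert-butyl-5-[2-({[tert-butyl(dimethyl)silyl]oxy}methyl)prop-2-en-1-yl]-5-methyl-1,3-dioxolan-4-one | C[C@@]1(CC(=C)CO[Si](C)(C)C(C)(C)C)O[C@H](OC1=O)C(C)(C)C
F2 | step 6 | (2R,5S)-2-tert-butyl-5-[2-({[tert-butyl(dimethyl)silyl]oxy}methyl)prop-2-en-1-yl]-5-methyl-1,3-dioxolan-4-ol (both C4 epimers) | C[C@@]1(CC(=C)CO[Si](C)(C)C(C)(C)C)O[C@H](OC1O)C(C)(C)C
F3 | step 6 | (2S)-4-({[tert-butyl(dimethyl)silyl]oxy}methyl)-2-hydroxy-2-methylpent-4-enal | C[C@@](O)(C=O)CC(=C)CO[Si](C)(C)C(C)(C)C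
F4 | step 6 | methyl (2Z,4S)-6-({[tert-butyl(dimethyl)silyl]oxy}methyl)-4-hydroxy-4-methylhepta-2,6-dienoate | COC(=O)/C=C\[C@@](C)(O)CC(=C)CO[Si](C)(C)C(C)(C)C
F5 | step 6 | (5S)-5-[2-({[tert-butyl(dimethyl)silyl]oxy}methyl)prop-2-en-1-yl]-5-methylfuran-2(5H)-one | C=C(CO[Si](C)(C)C(C)(C)C)C[C@]1(C)OC(=O)C=C1
F6 | step 6 | (5S)-5-{3-{[tert-butyl(dimethyl)silyl]oxy}-2-methyl-2-[(triethylsilyl)peroxy]propyl}-5-methylfuran-2(5H)-one (both C6 epimers) | CC[Si](CC)(CC)OOC(C)(CO[Si](C)(C)C(C)(C)C)C[C@]1(C)OC(=O)C=C1
F7 | step 6 | (5S)-5-[(2S)-2-hydroperoxy-3-hydroxy-2-methylpropyl]-5-methylfuran-2(5H)-one | C[C@](CO)(OO)C[C@]1(C)OC(=O)C=C1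
F8 | step 6 | (3S,4aS,7aS)-3-(hydroxymethyl)-3,4a-dimethyltetrahydrofuro[3,2-c][1,2]dioxin-6(3H)-one | C[C@@]1(CO)C[C@]2(C)OC(=O)C[C@@H]2OO1
F9 | step 3 | (2R,5S)-2-tert-butyl-5-methyl-5-(2-methylprop-2-en-1-yl)-1,3-dioxolan-4-one | C[C@@]1(CC(C)=C)O[C@H](OC1=O)C(C)(C)C
F10 | step 3 | (2R,5S)-2-tert-butyl-5-methyl-5-{[(2R)-2-methyloxiran-2-yl]methyl}-1,3-dioxolan-4-one | C[C@@]1(C[C@]2(C)CO2)O[C@H](OC1=O)C(C)(C)C
F11 | step 5 | (2S)-2-methyl-1-[(2S)-2-methyloxiran-2-yl]but-3-en-2-ol | C=C[C@@](C)(O)C[C@@]1(C)CO1
F12 | step 5 | (2S)-2-methyl-1-[(2S)-2-methyloxiran-2-yl]but-3-en-2-yl prop-2-enoate | C=CC(=O)O[C@](C)(C=C)C[C@@]1(C)CO1
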